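**Assumption:** in-situ reagent preparation and work-ups are not counted as steps; the commercial THF solution of 3,4,5-trimethoxyphenylmagnesium bromide is used. Target numbering: O1, C2 (aryl, S), C3 (CH2OH, R), C4 (aroyl, R), C5 (CH2), i.e. 2,3-trans / 3,4-cis.

## Retrosynthetic overview

1. Magnone B (11) ⇐ acyclic keto-diol 10. The only ring, the THF, is closed last through O1–C2 by anodic dehydrogenative benzylic C–H/O–H coupling, which also sets C2.
2. 10 ⇐ triol 9 ⇐ trans-aldol lactone 8. The lactone C=O becomes ring C5 and the lactone CH2O becomes the exocyclic CH2OH, so a trans-α,β-lactone maps onto the 3,4-cis THF.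
3. 8 ⇐ (R)-β-(3,4,5-trimethoxybenzyl)-γ-butyrolactone 6 + veratraldehyde 7 (C4 set anti to C3).
4. 6 ⇐ cyclopropane-fused lactone 3 + aryl Grignard/Cu, then decarboxylation; 3 ⇐ (R)-epichlorohydrin 1 + diethyl malonate 2 (C3 is the purchased stereocentre).
5. Ring order: cyclopropane + γ-lactone (step 1) → cyclopropane opened (step 2) → lactone opened (step 5) → THF formed (step 7).

## Route

**Step 1**
Reactants: 1, (R)-epichlorohydrin; 2, diethyl malonate
Product: 3, ethyl (1S,5R)-2-oxo-3-oxabicyclo[3.1.0]hexane-1-carboxylate
Conditions: NaOEt (1.05 equiv), EtOH, 0 °C → reflux, 18 h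
Reagents that add atoms: diethyl malonate, CCOC(=O)CC(=O)OCC (reactant 2)
Why: Double alkylation/lactonisation cascade (malonate opens the epoxide at CH2, the alkoxide re-closes an epoxide by expelling chloride, then 3-exo-tet opening at the stereocentre with inversion and lactonisation), which converts the purchased C–O stereocentre into the C–C stereocentre that becomes C3.

**Step 2**
Reactants: 3, cyclopropane lactone ester; 4, 3,4,5-trimethoxyphenylmagnesium bromide
Product: 5, ethyl (3S,4R)-2-oxo-4-(3,4,5-trimethoxybenzyl)tetrahydrofuran-3-carboxylate (trans major; C3 is epimerisable and removed in step 3)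
Conditions: 4 (1.5 equiv), CuI (10 mol %), THF, −40 → −10 °C; aq. NH4Cl
Reagents that add atoms: 3,4,5-trimethoxyphenylmagnesium bromide, COc1cc([Mg]Br)cc(OC)c1OC (reactant 4)
Why: Cu-catalysed homoconjugate (SN2-type) addition of the aryl cuprate at the unsubstituted CH2 of the doubly activated cyclopropane releases a malonate enolate and leaves the C4 stereocentre untouched.

**Step 3**
Reactants: 5, malonate-type lactone ester
Product: 6, (R)-4-(3,4,5-trimethoxybenzyl)dihydrofuran-2(3H)-one
Conditions: LiCl, H2O, DMSO, 140 °C
Reagents that add atoms: none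
Why: Krapcho dealkoxycarbonylation removes the ester; the β-stereocentre is not enolisable and is retained.

**Step 4**
Reactants: 6, (R)-β-benzyl lactone; 7, 3,4-dimethoxybenzaldehyde
Product: 8, (3S,4R)-3-[(RS)-(3,4-dimethoxyphenyl)(hydroxy)methyl]-4-(3,4,5-trimethoxybenzyl)dihydrofuran-2(3H)-one (carbinol epimers, both used)
Conditions: LiHMDS (1.1 equiv), THF, −78 °C; then 7; AcOH quench at −78 °C
Reagents that add atoms: 3,4-dimethoxybenzaldehyde, COc1ccc(C=O)cc1OC (reactant 7)
Why: Lithium enolate aldol addition in which the aldehyde approaches the face anti to the β-benzyl group, giving the trans-α,β-lactone and so setting the future C4; the carbinol centre is destroyed in step 6.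

**Step 5**
Reactants: 8, aldol lactone
Product: 9, (2R,3R)-2-[(RS)-(3,4-dimethoxyphenyl)(hydroxy)methyl]-3-(3,4,5-trimethoxybenzyl)butane-1,4-diol
Conditions: LiAlH4 (3 equiv), THF, 0 °C → rt; Rochelle salt work-up
Reagents that add atoms: none
Why: Hydride reduction of the lactone to the 1,4-diol turns the lactone carbonyl into the future C5H2OH without touching either stereocentre.

**Step 6**
Reactants: 9, triol
Product: 10, (2R,3R)-1-(3,4-dimethoxyphenyl)-4-hydroxy-2-(hydroxymethyl)-3-(3,4,5-trimethoxybenzyl)butan-1-one
Conditions: activated MnO2 (20 equiv), CH2Cl2, rt; filter, use directly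
Reagents that add atoms: none
Why: Chemoselective MnO2 oxidation of the electron-rich benzylic secondary alcohol (primary aliphatic alcohols are inert) under neutral conditions, so C4, now α to the ketone, is not epimerised.

**Step 7**
Reactants: 10, keto-diol
Product: 11, Magnone B, (3,4-dimethoxyphenyl)[(3R,4R,5S)-4-(hydroxymethyl)-5-(3,4,5-trimethoxyphenyl)tetrahydrofuran-3-yl]methanone
Conditions: undivided cell, graphite(+)/Pt(−), constant current (~1 mA cm⁻²), 2.1–2.2 F mol⁻¹, n-Bu4NBF4 (0.1 M), CH2Cl2/HFIP 4:1, 2,6-lutidine (2 equiv), 0 °C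
Reagents that add atoms: none
Why: Proposed new method: diastereoselective anodic dehydrogenative C(sp3)–H/O–H cyclisation — the trimethoxybenzyl ring (estimated Ep ≈ +1.4 V vs SCE) is oxidised in preference to the acyl-deactivated veratroyl ring (estimated ≈ +1.75 V), lutidine removes the acidified benzylic proton, the benzylic radical is oxidised at once (ECE) to a p-methoxy-stabilised cation that HFIP keeps alive, and the C5-OH captures it 5-exo (the C3-CH2OH could only form an oxetane) with the aryl group anti to the C3 and C4 substituents, giving the 2,3-trans (2S) ring while H2 forms at the cathode; the closest known reactions are anodic side-chain alkoxylation of methoxytoluenes and electrochemical or DDQ-type benzylic C–H lactonisation/etherification, none shown for stereoselective closure of a 2-aryl-THF on an unprotected keto-diol.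

## Compound list

1 | (R)-epichlorohydrin | ClC[C@H]1CO1 | starting material
2 | diethyl malonate | CCOC(=O)CC(=O)OCC | starting material
3 | ethyl (1S,5R)-2-oxo-3-oxabicyclo[3.1.0]hexane-1-carboxylate | CCOC(=O)[C@]12C[C@H]1COC2=O | intermediate
4 | 3,4,5-trimethoxyphenylmagnesium bromide | COc1cc([Mg]Br)cc(OC)c1OC | starting material
5 | ethyl (3S,4R)-2-oxo-4-(3,4,5-trimethoxybenzyl)tetrahydrofuran-3-carboxylate (trans major) | CCOC(=O)[C@H]1C(=O)OC[C@@H]1Cc1cc(OC)c(OC)c(OC)c1 | intermediate
6 | (R)-4-(3,4,5-trimethoxybenzyl)dihydrofuran-2(3H)-one | O=C1C[C@@H](Cc2cc(OC)c(OC)c(OC)c2)CO1 | intermediate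
7 | 3,4-dimethoxybenzaldehyde | COc1ccc(C=O)cc1OC | starting material
8 | (3S,4R)-3-[(RS)-(3,4-dimethoxyphenyl)(hydroxy)methyl]-4-(3,4,5-trimethoxybenzyl)dihydrofuran-2(3H)-one | COc1ccc(C(O)[C@H]2C(=O)OC[C@@H]2Cc3cc(OC)c(OC)c(OC)c3)cc1OC | intermediate
9 | (2R,3R)-2-[(RS)-(3,4-dimethoxyphenyl)(hydroxy)methyl]-3-(3,4,5-trimethoxybenzyl)butane-1,4-diol | COc1ccc(C(O)[C@@H](CO)[C@H](CO)Cc2cc(OC)c(OC)c(OC)c2)cc1OC | intermediate
10 | (2R,3R)-1-(3,4-dimethoxyphenyl)-4-hydroxy-2-(hydroxymethyl)-3-(3,4,5-trimethoxybenzyl)butan-1-one | COc1ccc(C(=O)[C@@H](CO)[C@H](CO)Cc2cc(OC)c(OC)c(OC)c2)cc1OC | intermediate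
11 | Magnone B | COc1ccc(C(=O)[C@H]2CO[C@H](c3cc(OC)c(OC)c(OC)c3)[C@H]2CO)cc1OC | target

## Summary

Total steps: 7. Longest linear sequence: 7 (from (R)-epichlorohydrin; 4 and 7 are purchased).

Steps most likely to fail:

1. **Step 7 (proposed new anodic cyclisation).** Risks are over-oxidation of the product at C2–H, capture of the cation by the ketone oxygen, and dehydration of the β-hydroxy ketone. Fallback with known chemistry: bring the C2–O bond in from a carbonyl instead of a C–H oxidation.
   - Run steps 2–5 with the aryl groups exchanged (3,4-dimethoxyphenylmagnesium bromide in step 2, 3,4,5-trimethoxybenzaldehyde in step 4; same (R)-epichlorohydrin).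
   - Close the THF by the classical acid-catalysed SN1 cyclodehydration of the benzylic triol (CSA, CH2Cl2; 2,3-trans).
   - Acetylate the CH2OH, oxidise the veratryl CH2 to the ketone with DDQ in aqueous dioxane/AcOH, and remove the acetate.
2. **Step 2 (aryl cuprate opening of the cyclopropane).** Aryl Grignards are less reactive than alkyl ones here and may attack a carbonyl. Fallback: open 3 with iodide (NaI/TMSCl, MeCN) to the β-iodomethyl lactone ester, decarboxylate (Krapcho), form the alkylzinc iodide and Negishi-couple it with 5-bromo-1,2,3-trimethoxybenzene to reach 6.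
3. **Step 6 (selective oxidation to a fragile β-hydroxy ketone).** Keto-diol 10 may dehydrate, undergo retro-aldol loss of formaldehyde, or epimerise at C4. Fallback: postpone the ketone. Silylate the carbinol of 8 (TBSOTf), reduce with LiAlH4, ring-close the resulting diol, remove the silyl group (TBAF) and oxidise the ring-closed benzylic alcohol with MnO2 as the last step (two extra steps).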